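The route rests on cutting the trisubstituted C6'=C7' olefin (side chain numbered from the benzylic C1'), whose C7' methyl lies cis to the C5' carbinol carbon. A ruthenium-catalysed ring-closing metathesis of an acrylate ester forms this double bond inside a five-membered butenolide ring (C5'–O–C(=O)–C7'=C6'): the ring fixes the olefin geometry, the ester joins the aryl head to the hydroxygeranyl tail, and the lactone carbonyl carbon is kept as the latent C7' methyl. The precursor is the ester of an (S)-vinyl carbinol (C5' from (S)-epichlorohydrin) with a 2-substituted acrylic acid carrying the silyl-protected tail; the hydroquinone is masked as its dimethyl ether.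

Key step: step 13

Remark: the side chain is numbered C1' (benzylic) to C16' (terminal CH2OH), and geranylacetone is assumed to be purchased as the single (5E) isomer.

Step 1
Reactants: 1 geranylacetone, (5E)-6,10-dimethylundeca-5,9-dien-2-one
Product: 2 (5E,9E)-11-hydroxy-6,10-dimethylundeca-5,9-dien-2-one
Conditions: SeO2 (0.2 equiv), t-BuOOH (3 equiv), salicylic acid (0.1 equiv), CH2Cl2, 0 °C → rt
Reagents that add atoms: selenium dioxide, O=[Se]=O; tert-butyl hydroperoxide, CC(C)(C)OO
Why: Riley-type allylic oxidation with catalytic SeO2 (ene reaction, then [2,3]-sigmatropic shift) should attack the terminal, most accessible trisubstituted olefin at its (E)-methyl group and give the (E)-allylic alcohol, while the ketone does not react at room temperature.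

Step 2
Reactants: 2 (5E,9E)-11-hydroxy-6,10-dimethylundeca-5,9-dien-2-one
Product: 3 (5E,9E)-11-[(tert-butyldiphenylsilyl)oxy]-6,10-dimethylundeca-5,9-dien-2-one
Conditions: TBDPSCl, imidazole, CH2Cl2, rt
Reagents that add atoms: tert-butyl(chloro)diphenylsilane, CC(C)(C)[Si](Cl)(c1ccccc1)c1ccccc1
Why: Standard silylation of a primary allylic alcohol; the acid-stable TBDPS group is chosen so that a primary TBS ether can later be cleaved beside it.

Step 3
Reactants: 3 (5E,9E)-11-[(tert-butyldiphenylsilyl)oxy]-6,10-dimethylundeca-5,9-dien-2-one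
Product: 4 2,4,6-triisopropylbenzenesulfonyl hydrazone of ketone 3, (E) at C=N
Conditions: 2,4,6-(i-Pr)3C6H2SO2NHNH2, THF, rt
Reagents that add atoms: 2,4,6-triisopropylbenzenesulfonohydrazide, CC(C)c1cc(C(C)C)c(S(=O)(=O)NN)c(C(C)C)c1
Why: Condensation of a methyl ketone with an arenesulfonyl hydrazide should give the hydrazone, mainly with the sulfonamide nitrogen on the methyl side.

Step 4
Reactants: 4 2,4,6-triisopropylbenzenesulfonyl hydrazone of ketone 3
Product: 6 (5E,9E)-11-[(tert-butyldiphenylsilyl)oxy]-6,10-dimethyl-2-methylideneundeca-5,9-dienoic acid, via vinyllithium 5 (not isolated)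
Conditions: n-BuLi (2.2 equiv), TMEDA, THF, −78 °C → 0 °C; then CO2, −78 °C → rt; 1 M HCl
Reagents that add atoms: carbon dioxide, O=C=O
Why: Shapiro reaction: the dianion formed by deprotonation at the methyl group loses sulfinate and N2 to give the less substituted 1-alken-2-yllithium, which is carboxylated to the 2-substituted acrylic acid.

Step 5
Reactants: 7 4-methoxy-2-methylphenol
Product: 8 2-hydroxy-5-methoxy-3-methylbenzaldehyde
Conditions: MgCl2, Et3N, (CH2O)n, MeCN, reflux
Reagents that add atoms: paraformaldehyde (as formaldehyde), C=O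
Why: Casnati–Skattebøl ortho-formylation through the chloromagnesium phenoxide can occur only at the single free position ortho to the hydroxyl group.

Step 6
Reactants: 8 2-hydroxy-5-methoxy-3-methylbenzaldehyde
Product: 9 2,5-dimethoxy-3-methylbenzaldehyde
Conditions: MeI, K2CO3, DMF, rt → 40 °C
Reagents that add atoms: iodomethane, CI
Why: Williamson O-methylation of the phenoxide.

Step 7
Reactants: 9 2,5-dimethoxy-3-methylbenzaldehyde
Product: 10 (2,5-dimethoxy-3-methylphenyl)methanol
Conditions: NaBH4, MeOH, 0 °C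
Reagents that add atoms: none
Why: Hydride reduction of an aryl aldehyde to the benzylic alcohol.

Step 8
Reactants: 10 (2,5-dimethoxy-3-methylphenyl)methanol
Product: 11 1-(chloromethyl)-2,5-dimethoxy-3-methylbenzene
Conditions: SOCl2, CH2Cl2, 0 °C → rt
Reagents that add atoms: thionyl chloride, ClS(Cl)=O
Why: Chlorodehydroxylation of an electron-rich benzylic alcohol through its chlorosulfite.

Step 9
Reactants: 12 (S)-epichlorohydrin, (2S)-2-(chloromethyl)oxirane; 13 (trimethylsilyl)acetylene
Product: 14 (2S)-1-chloro-5-(trimethylsilyl)pent-4-yn-2-ol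
Conditions: 13, n-BuLi, THF, −78 °C; BF3·OEt2; then 12, −78 °C
Reagents that add atoms: none
Why: Yamaguchi alkynylation: the lithium acetylide opens the BF3-activated epoxide at its unsubstituted carbon, so no bond at the stereocentre is broken and the (S) centre of 12 becomes C5'.

Step 10
Reactants: 14 (2S)-1-chloro-5-(trimethylsilyl)pent-4-yn-2-ol
Product: 17 (3S)-hex-1-en-5-yn-3-ol, via silylalkynyl epoxide 15 (not isolated), via silylated enynol 16 (not isolated)
Conditions: Me3S+ I− (4 equiv), n-BuLi (3.8 equiv), THF, −20 °C → rt; then MeOH, K2CO3, rt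
Reagents that add atoms: trimethylsulfonium iodide, C[S+](C)C.[I-]
Why: Sulfonium-ylide homologation of a terminal epoxide to an allylic alcohol: the ylide first closes the chlorohydrin as a base, then opens the epoxide at CH2 and the β-alkoxy sulfonium salt eliminates Me2S, after which methanolysis removes the alkynyl silane in the same flask; the carbinol C–O bond is never broken.

Step 11
Reactants: 17 (3S)-hex-1-en-5-yn-3-ol; 11 1-(chloromethyl)-2,5-dimethoxy-3-methylbenzene
Product: 19 (3S,5E)-7-(2,5-dimethoxy-3-methylphenyl)-5-methylhepta-1,5-dien-3-ol, via alkenylalane 18 (not isolated)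
Conditions: Me3Al (3 equiv), Cp2ZrCl2 (0.25 equiv), CH2Cl2, 0 °C → rt; volatiles removed; then 11 (1.1 equiv), Pd(PPh3)4 (5 mol %), THF, rt → 45 °C; aq. potassium sodium tartrate
Reagents that add atoms: trimethylaluminium, C[Al](C)C
Why: Negishi zirconium-catalysed carboalumination adds CH3 and Al syn across the terminal alkyne with the methyl on the internal carbon (the hydroxyl is masked in situ as its dimethylaluminium alkoxide and the vinyl group reacts far more slowly), and zerovalent-palladium-catalysed cross-coupling of the (E)-alkenylalane with the benzylic chloride proceeds with retention, which fixes the C2'=C3' geometry.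

Step 12
Reactants: 19 (3S,5E)-7-(2,5-dimethoxy-3-methylphenyl)-5-methylhepta-1,5-dien-3-ol; 6 (5E,9E)-11-[(tert-butyldiphenylsilyl)oxy]-6,10-dimethyl-2-methylideneundeca-5,9-dienoic acid
Product: 20 (3S,5E)-7-(2,5-dimethoxy-3-methylphenyl)-5-methylhepta-1,5-dien-3-yl (5E,9E)-11-[(tert-butyldiphenylsilyl)oxy]-6,10-dimethyl-2-methylideneundeca-5,9-dienoate
Conditions: EDC·HCl, DMAP, CH2Cl2, 0 °C → rt
Reagents that add atoms: none
Why: Steglich-type carbodiimide esterification acylates the secondary allylic hydroxyl without touching the C5' stereocentre.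

Step 13
Reactants: 20 (S)-vinyl carbinol ester of the 2-substituted acrylic acid
Product: 21 (5S)-3-{(3E,7E)-9-[(tert-butyldiphenylsilyl)oxy]-4,8-dimethylnona-3,7-dien-1-yl}-5-[(2E)-4-(2,5-dimethoxy-3-methylphenyl)-2-methylbut-2-en-1-yl]furan-2(5H)-one
Conditions: second-generation Grubbs catalyst RuCl2(=CHPh)(PCy3)(H2IMes) (5–10 mol %), CH2Cl2 (0.003 M), 40 °C, argon sweep
Reagents that add atoms: none
Why: The ruthenium benzylidene exchanges onto the monosubstituted C6' vinyl group, the new alkylidene adds to the 1,1-disubstituted acrylate olefin in a [2+2] step and the metallacyclobutane cycloreverts with loss of ethylene; this is ring-closing metathesis of an allylic 2-alkylacrylate to an α-substituted butenolide, a well-precedented closure. The ring closed is the five-membered lactone C5'–O–C(=O)–C7'=C6', formed by joining the two olefin termini across the ester tether. No stereocentre is created, and C5', taken from epichlorohydrin, is not involved in any bond change. A five-membered ring can hold only a cis olefin, so the carbonyl carbon (the later C7' methyl) is placed cis to C5' and the C8' chain trans. Chemoselectivity rests on the substrate: the three chain olefins are trisubstituted and could close only four- or eight-membered rings, and high dilution suppresses intermolecular metathesis of the vinyl group.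

Step 14
Reactants: 21 α-substituted (S)-butenolide
Product: 22 (2Z,4S,6E)-2-{(3E,7E)-9-[(tert-butyldiphenylsilyl)oxy]-4,8-dimethylnona-3,7-dien-1-yl}-8-(2,5-dimethoxy-3-methylphenyl)-6-methylocta-2,6-diene-1,4-diol
Conditions: i-Bu2AlH (4 equiv), CH2Cl2, −78 °C → 0 °C; aq. potassium sodium tartrate
Reagents that add atoms: none
Why: 1,2-Reduction of the unsaturated lactone by i-Bu2AlH through the lactol gives the (Z)-2-ene-1,4-diol with the ring-derived geometry retained, and the non-basic conditions spare the epimerisable γ-stereocentre.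

Step 15
Reactants: 22 (Z)-enediol
Product: 23 bis(tert-butyldimethylsilyl) ether of diol 22
Conditions: TBSCl (3 equiv), imidazole, DMF, rt
Reagents that add atoms: tert-butyl(chloro)dimethylsilane, CC(C)(C)[Si](C)(C)Cl
Why: Exhaustive silylation of the primary and the secondary allylic hydroxyl groups.

Step 16
Reactants: 23 bis(tert-butyldimethylsilyl) ether of diol 22
Product: 24 (2Z,4S,6E)-4-[(tert-butyldimethylsilyl)oxy]-2-{(3E,7E)-9-[(tert-butyldiphenylsilyl)oxy]-4,8-dimethylnona-3,7-dien-1-yl}-8-(2,5-dimethoxy-3-methylphenyl)-6-methylocta-2,6-dien-1-ol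
Conditions: CSA (0.1 equiv), MeOH/CH2Cl2 (1:1), −10 °C → 0 °C; Et3N quench
Reagents that add atoms: none
Why: Acid-catalysed methanolysis is sterically controlled and should cleave the primary TBS ether much faster than the secondary TBS ether or the acid-stable primary TBDPS ether.

Step 17
Reactants: 24 primary allylic alcohol with C5' silyl ether
Product: 26 (2E,6E,10E,12S,14E)-12-[(tert-butyldimethylsilyl)oxy]-1-[(tert-butyldiphenylsilyl)oxy]-16-(2,5-dimethoxy-3-methylphenyl)-2,6,10,14-tetramethylhexadeca-2,6,10,14-tetraene, via allylic mesylate 25 (not isolated)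
Conditions: Ms2O (1.3 equiv), Et3N (2 equiv), THF, −40 °C; then LiBHEt3 (4 equiv), −40 °C → 0 °C
Reagents that add atoms: none
Why: Sulfonylation followed by SN2 hydride displacement of the primary allylic mesylate by LiBHEt3 turns CH2OH into the C7' methyl without allylic transposition, since the C6' terminus next to the silyloxy-bearing C5' is hindered.

Step 18
Reactants: 26 bis-silyl ether with the C7' methyl in place
Product: 27 (2E,6E,10E,12S,14E)-16-(2,5-dimethoxy-3-methylphenyl)-2,6,10,14-tetramethylhexadeca-2,6,10,14-tetraene-1,12-diol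
Conditions: n-Bu4NF (4 equiv), THF, rt
Reagents that add atoms: none
Why: Fluoride-induced desilylation removes the TBS and the TBDPS ether in one operation.

Step 19
Reactants: 27 diol dimethyl ether
Product: 29 2-[(2E,5S,6E,10E,14E)-5,16-dihydroxy-3,7,11,15-tetramethylhexadeca-2,6,10,14-tetraen-1-yl]-6-methylbenzene-1,4-diol (CNP0151872.1), via quinone 28 (not isolated)
Conditions: (NH4)2Ce(NO3)6 (2.5 equiv), MeCN/H2O (2:1), 0 °C, 15 min; Et2O extraction; then aq. Na2S2O4, rt, argon
Reagents that add atoms: water, O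
Why: Oxidative demethylation of the 1,4-dimethoxyarene by tetravalent cerium (two one-electron oxidations with water adding at the methoxy-bearing carbons) gives the benzoquinone, which dithionite reduces to the hydroquinone during work-up; the short, cold oxidation should leave the olefins and allylic alcohols untouched.

Compound list
1 | geranylacetone, (5E)-6,10-dimethylundeca-5,9-dien-2-one | CC(=O)CC/C=C(\C)CCC=C(C)C | starting material
2 | (5E,9E)-11-hydroxy-6,10-dimethylundeca-5,9-dien-2-one | CC(=O)CC/C=C(\C)CC/C=C(\C)CO | intermediate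
3 | (5E,9E)-11-[(tert-butyldiphenylsilyl)oxy]-6,10-dimethylundeca-5,9-dien-2-one | CC(=O)CC/C=C(\C)CC/C=C(\C)CO[Si](c1ccccc1)(c1ccccc1)C(C)(C)C | intermediate
4 | N'-[(2E,5E,9E)-11-[(tert-butyldiphenylsilyl)oxy]-6,10-dimethylundeca-5,9-dien-2-ylidene]-2,4,6-tri(propan-2-yl)benzenesulfonohydrazide | C/C(CC/C=C(\C)CC/C=C(\C)CO[Si](c1ccccc1)(c1ccccc1)C(C)(C)C)=N\NS(=O)(=O)c1c(C(C)C)cc(C(C)C)cc1C(C)C | intermediate
5 | [(5E,9E)-11-[(tert-butyldiphenylsilyl)oxy]-6,10-dimethylundeca-1,5,9-trien-2-yl]lithium | [Li]C(=C)CC/C=C(\C)CC/C=C(\C)CO[Si](c1ccccc1)(c1ccccc1)C(C)(C)C | intermediate (not isolated)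
6 | (5E,9E)-11-[(tert-butyldiphenylsilyl)oxy]-6,10-dimethyl-2-methylideneundeca-5,9-dienoic acid | C=C(C(=O)O)CC/C=C(\C)CC/C=C(\C)CO[Si](c1ccccc1)(c1ccccc1)C(C)(C)C | intermediate
7 | 4-methoxy-2-methylphenol | Cc1cc(OC)ccc1O | starting material
8 | 2-hydroxy-5-methoxy-3-methylbenzaldehyde | O=Cc1cc(OC)cc(C)c1O | intermediate
9 | 2,5-dimethoxy-3-methylbenzaldehyde | O=Cc1cc(OC)cc(C)c1OC | intermediate
10 | (2,5-dimethoxy-3-methylphenyl)methanol | OCc1cc(OC)cc(C)c1OC | intermediate
11 | 1-(chloromethyl)-2,5-dimethoxy-3-methylbenzene | ClCc1cc(OC)cc(C)c1OC | intermediate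
12 | (S)-epichlorohydrin, (2S)-2-(chloromethyl)oxirane | ClC[C@@H]1CO1 | starting material
13 | (trimethylsilyl)acetylene | C#C[Si](C)(C)C | starting material
14 | (2S)-1-chloro-5-(trimethylsilyl)pent-4-yn-2-ol | ClC[C@@H](O)CC#C[Si](C)(C)C | intermediate
15 | (2S)-2-[3-(trimethylsilyl)prop-2-yn-1-yl]oxirane | C1[C@@H](O1)CC#C[Si](C)(C)C | intermediate (not isolated)
16 | (3S)-6-(trimethylsilyl)hex-1-en-5-yn-3-ol | C=C[C@@H](O)CC#C[Si](C)(C)C | intermediate (not isolated)
17 | (3S)-hex-1-en-5-yn-3-ol | C=C[C@@H](O)CC#C | intermediate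
18 | dimethylaluminium alkoxide of (3S,5E)-6-(dimethylalumanyl)-5-methylhexa-1,5-dien-3-ol | C=C[C@@H](O[Al](C)C)C/C(C)=C/[Al](C)C | intermediate (not isolated)
19 | (3S,5E)-7-(2,5-dimethoxy-3-methylphenyl)-5-methylhepta-1,5-dien-3-ol | C=C[C@@H](O)C/C(C)=C/Cc1cc(OC)cc(C)c1OC | intermediate
20 | (3S,5E)-7-(2,5-dimethoxy-3-methylphenyl)-5-methylhepta-1,5-dien-3-yl (5E,9E)-11-[(tert-butyldiphenylsilyl)oxy]-6,10-dimethyl-2-methylideneundeca-5,9-dienoate | C=C[C@@H](OC(=O)C(=C)CC/C=C(\C)CC/C=C(\C)CO[Si](c1ccccc1)(c1ccccc1)C(C)(C)C)C/C(C)=C/Cc1cc(OC)cc(C)c1OC | intermediate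
21 | (5S)-3-{(3E,7E)-9-[(tert-butyldiphenylsilyl)oxy]-4,8-dimethylnona-3,7-dien-1-yl}-5-[(2E)-4-(2,5-dimethoxy-3-methylphenyl)-2-methylbut-2-en-1-yl]furan-2(5H)-one | O=C1O[C@@H](C/C(C)=C/Cc2cc(OC)cc(C)c2OC)C=C1CC/C=C(\C)CC/C=C(\C)CO[Si](c1ccccc1)(c1ccccc1)C(C)(C)C | intermediate
22 | (2Z,4S,6E)-2-{(3E,7E)-9-[(tert-butyldiphenylsilyl)oxy]-4,8-dimethylnona-3,7-dien-1-yl}-8-(2,5-dimethoxy-3-methylphenyl)-6-methylocta-2,6-diene-1,4-diol | OC/C(CC/C=C(\C)CC/C=C(\C)CO[Si](c1ccccc1)(c1ccccc1)C(C)(C)C)=C\[C@@H](O)C/C(C)=C/Cc1cc(OC)cc(C)c1OC | intermediate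
23 | 1,4-bis(tert-butyldimethylsilyl) ether of diol 22 | CC(C)(C)[Si](C)(C)OC/C(CC/C=C(\C)CC/C=C(\C)CO[Si](c1ccccc1)(c1ccccc1)C(C)(C)C)=C\[C@@H](O[Si](C)(C)C(C)(C)C)C/C(C)=C/Cc1cc(OC)cc(C)c1OC | intermediate
24 | (2Z,4S,6E)-4-[(tert-butyldimethylsilyl)oxy]-2-{(3E,7E)-9-[(tert-butyldiphenylsilyl)oxy]-4,8-dimethylnona-3,7-dien-1-yl}-8-(2,5-dimethoxy-3-methylphenyl)-6-methylocta-2,6-dien-1-ol | OC/C(CC/C=C(\C)CC/C=C(\C)CO[Si](c1ccccc1)(c1ccccc1)C(C)(C)C)=C\[C@@H](O[Si](C)(C)C(C)(C)C)C/C(C)=C/Cc1cc(OC)cc(C)c1OC | intermediate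
25 | methanesulfonate of alcohol 24 | CS(=O)(=O)OC/C(CC/C=C(\C)CC/C=C(\C)CO[Si](c1ccccc1)(c1ccccc1)C(C)(C)C)=C\[C@@H](O[Si](C)(C)C(C)(C)C)C/C(C)=C/Cc1cc(OC)cc(C)c1OC | intermediate (not isolated)
26 | (2E,6E,10E,12S,14E)-12-[(tert-butyldimethylsilyl)oxy]-1-[(tert-butyldiphenylsilyl)oxy]-16-(2,5-dimethoxy-3-methylphenyl)-2,6,10,14-tetramethylhexadeca-2,6,10,14-tetraene | C/C(CC/C=C(\C)CC/C=C(\C)CO[Si](c1ccccc1)(c1ccccc1)C(C)(C)C)=C\[C@@H](O[Si](C)(C)C(C)(C)C)C/C(C)=C/Cc1cc(OC)cc(C)c1OC | intermediate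
27 | (2E,6E,10E,12S,14E)-16-(2,5-dimethoxy-3-methylphenyl)-2,6,10,14-tetramethylhexadeca-2,6,10,14-tetraene-1,12-diol | C/C(CC/C=C(\C)CC/C=C(\C)CO)=C\[C@@H](O)C/C(C)=C/Cc1cc(OC)cc(C)c1OC | intermediate
28 | 2-[(2E,5S,6E,10E,14E)-5,16-dihydroxy-3,7,11,15-tetramethylhexadeca-2,6,10,14-tetraen-1-yl]-6-methylcyclohexa-2,5-diene-1,4-dione | C/C(CC/C=C(\C)CC/C=C(\C)CO)=C\[C@@H](O)C/C(C)=C/CC1=CC(=O)C=C(C)C1=O | intermediate (not isolated)
29 | 2-[(2E,5S,6E,10E,14E)-5,16-dihydroxy-3,7,11,15-tetramethylhexadeca-2,6,10,14-tetraen-1-yl]-6-methylbenzene-1,4-diol (CNP0151872.1) | C/C(=C\CC/C(C)=C/CC/C(C)=C/[C@@H](O)C/C(C)=C/Cc1cc(O)cc(C)c1O)CO | target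

Total step count: 19 steps.
Longest linear sequence: 13 steps (steps 5–8, then 11–19, from 4-methoxy-2-methylphenol).

Steps most likely to fail

1. Step 11. The alkenylalane carries an aluminium alkoxide and may transfer its alkenyl group to palladium only slowly, so that methyl transfer, protodealumination or slow attack on the vinyl group erode the one-pot benzylation. The fallback sets out from 17 and comes back at 19 with the coupling roles reversed. The same carboalumination is quenched with I2 to give the isolable vinyl iodide (3S,5E)-6-iodo-5-methylhexa-1,5-dien-3-ol F1. Chloride 11 is converted with Zn dust and LiCl in THF into (2,5-dimethoxy-3-methylbenzyl)zinc chloride F2. Negishi coupling of F1 with excess F2 (Pd(PPh3)4 or PdCl2(dppf), THF, rt) should give 19 with retention of the olefin geometry.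

2. Step 13. Closure onto the electron-poor 1,1-disubstituted acrylate may be slow enough for oligomerisation through the vinyl group or catalyst decay to dominate. The fallback sets out from 4 and 19 and comes back at 22; it replaces the ester tether by a silaketal. Vinyllithium 5, generated from 4 as in step 4, is trapped with paraformaldehyde to give (5E,9E)-11-[(tert-butyldiphenylsilyl)oxy]-6,10-dimethyl-2-methylideneundeca-5,9-dien-1-ol F3. Alcohol 19 is treated with excess i-Pr2SiCl2 and Et3N to give the chlorosilane chloro{[(3S,5E)-7-(2,5-dimethoxy-3-methylphenyl)-5-methylhepta-1,5-dien-3-yl]oxy}di(propan-2-yl)silane F4, and the excess reagent is removed in vacuo. F4 with F3 and imidazole gives the mixed bis(alkoxy)diisopropylsilane of 19 and F3 F5. Ring-closing metathesis with the same second-generation Grubbs catalyst (toluene, 80 °C) closes the seven-membered (4S)-6-{(3E,7E)-9-[(tert-butyldiphenylsilyl)oxy]-4,8-dimethylnona-3,7-dien-1-yl}-4-[(2E)-4-(2,5-dimethoxy-3-methylphenyl)-2-methylbut-2-en-1-yl]-2,2-di(propan-2-yl)-4,7-dihydro-1,3,2-dioxasilepine F6, whose ring again forces the C6'=C7' olefin cis. HF·pyridine buffered with pyridine (THF, 0 °C) removes the silylene while the TBDPS ether survives and delivers diol 22 directly.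

3. Step 4. The vinyllithium may be quenched by proton transfer before it meets CO2, or the dianion may form partly on the methylene side, giving the olefin or a regioisomeric acid. The fallback sets out from 3 and comes back at 6 through palladium-catalysed carbonylation. Kinetic enolisation of 3 on the methyl side with LiN(i-Pr)2 (THF, −78 °C) and trapping with PhNTf2 gives (5E,9E)-11-[(tert-butyldiphenylsilyl)oxy]-6,10-dimethylundeca-1,5,9-trien-2-yl trifluoromethanesulfonate F7. Hydroxycarbonylation of F7 (Pd(OAc)2, dppf, KOAc, CO 1 atm, DMF, rt; aqueous work-up) should give acid 6.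

Further compounds
F1 | step 11 | (3S,5E)-6-iodo-5-methylhexa-1,5-dien-3-ol | C=C[C@@H](O)C/C(C)=C/I
F2 | step 11 | (2,5-dimethoxy-3-methylbenzyl)zinc chloride | Cl[Zn]Cc1cc(OC)cc(C)c1OC
F3 | step 13 | (5E,9E)-11-[(tert-butyldiphenylsilyl)oxy]-6,10-dimethyl-2-methylideneundeca-5,9-dien-1-ol | C=C(CO)CC/C=C(\C)CC/C=C(\C)CO[Si](c1ccccc1)(c1ccccc1)C(C)(C)C
F4 | step 13 | chloro{[(3S,5E)-7-(2,5-dimethoxy-3-methylphenyl)-5-methylhepta-1,5-dien-3-yl]oxy}di(propan-2-yl)silane | C=C[C@@H](O[Si](Cl)(C(C)C)C(C)C)C/C(C)=C/Cc1cc(OC)cc(C)c1OC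
F5 | step 13 | mixed bis(alkoxy)diisopropylsilane of 19 and F3 | C=C[C@@H](O[Si](C(C)C)(C(C)C)OCC(=C)CC/C=C(\C)CC/C=C(\C)CO[Si](c1ccccc1)(c1ccccc1)C(C)(C)C)C/C(C)=C/Cc1cc(OC)cc(C)c1OC
F6 | step 13 | (4S)-6-{(3E,7E)-9-[(tert-butyldiphenylsilyl)oxy]-4,8-dimethylnona-3,7-dien-1-yl}-4-[(2E)-4-(2,5-dimethoxy-3-methylphenyl)-2-methylbut-2-en-1-yl]-2,2-di(propan-2-yl)-4,7-dihydro-1,3,2-dioxasilepine | CC(C)[Si]1(C(C)C)OCC(CC/C=C(\C)CC/C=C(\C)CO[Si](c2ccccc2)(c2ccccc2)C(C)(C)C)=C[C@H](C/C(C)=C/Cc2cc(OC)cc(C)c2OC)O1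
F7 | step 4 | (5E,9E)-11-[(tert-butyldiphenylsilyl)oxy]-6,10-dimethylundeca-1,5,9-trien-2-yl trifluoromethanesulfonate | C=C(OS(=O)(=O)C(F)(F)F)CC/C=C(\C)CC/C=C(\C)CO[Si](c1ccccc1)(c1ccccc1)C(C)(C)C
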